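- I began with the small charge of the east run, in which two substrate hands, charged as a racemate, react away to products under a held gas with a racemization catalyst present; the flask below has a middle charge.

| flask | left-handed substrate | right-handed substrate | gas | racemization catalyst | remark | time |
|---|---|---|---|---|---|---|
| east | 0.18 M | 0.18 M | 16 mM (held) | 9.6 mM | run made earlier |  |
| south-west | 0.74 M | 0.74 M | 16 mM (held) | 9.6 mM | run made earlier |  |
| north | 0.37 M | 0.37 M | 16 mM (held) | 19 mM | run made earlier |  |
| flask | 0.37 M | 0.37 M | 16 mM (held) | 9.6 mM |  | 8.0 h |

- east (time / h: left-handed substrate / %, right-handed substrate / %): 0.417: 45, 45; 0.833: 42, 44; 2.00: 29, 33; 5.00: 14, 9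
- south-west (time / h: left-handed substrate / %, right-handed substrate / %): 1.33: 42, 43; 2.50: 32, 32; 4.00: 25, 29; 5.00: 20, 24
- north (time / h: left-handed substrate / %, right-handed substrate / %): 0.417: 46, 50; 0.833: 47, 44; 2.00: 30, 33; 5.00: 13, 18

(scatter of a reading: 2 percentage points)

- partner is single-handed; left-handed substrate and right-handed substrate are mirror images of each other, charged as a racemate, each of them at the stated concentration
- the numbers in the tables scatter with a standard deviation of 2 percentage points
- at the start none of the gas is in solution
- an excess is the difference of the two amounts in percent of their sum
- an excess is below zero if the other one leads
- the handed part of partner does not stay in what it makes, so the products of the two hands are mirror images too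

* part of the left-handed substrate and right-handed substrate charged together that has reacted at 8.0 h
* excess of left-handed product over right-handed product in the product at 8.0 h
* excess of right-handed substrate over left-handed substrate among what is left of the two at 8.0 h

- After 5.00 h the east run held 23.0 % of its substrate. I replaced its curve by a mean, the logarithm of charged over left divided by the time (a pseudo-first-order constant), which gave 0.294 /h.
- The south-west run, with its large charge, gave 0.164 /h, less than the east run, so I needed a constant read at the loading of the flask.
- The north run has that loading with twice the catalyst, a difference I set aside as an assumption. I took its mean loss constant, the logarithm of charged over left divided by the time, 0.234 /h, for the flask. This reading was less than the east one and more than the south-west one, and for the flask I reckoned from it 84.6 % reacted at 8.0 h.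
- The weak link was the stretch beyond 5.00 h, because by then the north run held 0.229 M of substrate, less than the east charge of 0.360 M. Using the east constant for that stretch, I reached 87.2 %, and I committed to that pair as my range.
- I reckoned no excess myself. The forecast gave 86 % reacted (80 % to 91 %), a product excess of 5 % (0 % to 20 %) and a substrate excess of 12 % (−2 % to 35 %), saying: “Racemization therefore cannot be pinned down, because product was never measured.”
- The flask gave 85.8 % reacted, a substrate excess of 6.16 % and a product excess of 36.9 %, above the forecast's range. With the turning of left-handed into right-handed substrate struck out both ways, the flask's product excess was 14.8 %.

    gas ⇌ partner, rate k1*(csat - [partner]) (kL = 0.00580 /s)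
    left-handed substrate + racemization catalyst ⇌ right-handed substrate + racemization catalyst, rate k2*[racemization catalyst]*[left-handed substrate] forward; the back reaction follows from the equilibrium constant (k = 0.0280 /M/s)
    partner + left-handed substrate → left-handed product (k = 0.00830 /M/s)
    partner + right-handed substrate → right-handed product (k = 0.00350 /M/s)
    partner → decomposed reagent (k = 1.90 × 10⁻⁴ /s)

- The flask's own mean loss constant came to 0.244 /h, against the carried 0.234 /h. For a neighbour flask with 0.0038 M of racemization catalyst, the carried constant gives 84.6 % reacted, and that neighbour flask reacted to 85.2 %.

The data are calculated for an exercise; scatter was added.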